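If we charge D with Z and let the living ends Q grow while step 3 turns them into J, we want to know how many units of D, held as E, the average chain carries by the end of the run.

D 11 mM; Z 5.1 mol%; time 50 h

    D + Z → Q + E (k1 = 1.37 L mol⁻¹ h⁻¹)
    D + Q → E + Q, rate k2*[Q]*[D] (k2 = 44.5 L mol⁻¹ h⁻¹)
    Q → J (k3 = 0.0331 h⁻¹)

* whether the average number of monomer units in a chain (chains begun, living or dead) reaches 7.0 by 50 h (yes / no)
* average number of monomer units in a chain (chains begun, living or dead) at 50 h

- the average divides the monomer in chains by the number of chains begun, living and dead together
- run time (flask): 50 h

A living end Q lasts 30.2 h on average, and at the charged D it adds 0.489 h⁻¹, so one lifetime builds 14.8 units, the kinetic chain length: the units a living end adds in its lifetime at the charged D. That stands above the wanted 7.0, but it flatters the flask. The half-life of Z by step 1 at the charged D is 46.0 h, close to the run of 50 h, so chains begin throughout the run.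

The run spans 1.65 lifetimes. With starts spread evenly, the average chain has built a share 0.511 of the kinetic chain length, and with its first unit from step 1 that gives 8.56 units. But D does not stay at its charge. At the charged D, step 1 uses 52.9% of Z, so on this reckoning these chains take 23.1% of D. Growing on the mean D brings the length down to 7.69, still above the wanted length. Starts also slow as Z is used, and we leave that uncomputed. We commit to an estimate between 7.69 and 8.56, so the answer is yes.

The forecast also said yes, with 8.4 and a range of 7.9 to 9, on the grounds that “only about half of the 0.56 mM initiator has started chains by 50 h”. Its 8.4 lies between our two estimates.

The simulation answers yes, with 8.46 at 50 h. The flask passed 7.0 at 34.4 h, with 13.8% of the D reacted. At 25.0 h the kinetic chain length, counted over the lifetimes elapsed, gives 5.73, and the flask stands at 5.80. For the same flask run to twice the time, the count gives 11.5 at the charged D and 9.25 at the D left at 50.0 h, and that run reaches 10.5.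

(The constants were set for the occasion; the result is computed.)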